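Numbering used throughout: cyclohexane C1 (O), C2 (oxanyl), C4 (Br), C5 (Cl, CH3); oxane O1, C2 (quaternary), C5 (Br), C6 (CMe2).
Retrosynthesis: C5–Cl and C4–Br go back through a C4/C5 bromonium ion to the trans-diaxial 5-bromo-4-ol, its epoxide and the C4=C5 alkene; then the cuts are C4=C5 (metathesis), C1–C6 (methallylation), oxane O1–C6 with C5–Br (bromoetherification) and the C2–C3 bond of the carbocycle (allyl opening of epoxygeraniol).
Forward order: geraniol, epoxy alcohol, allyl diol (chain joined), oxane ring, aldehyde, methallyl carbinol, cyclohexene by metathesis, silyl ether, epoxide, bromohydrin, halogen relay, desilylation.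
Feature used: on the chair anchored by the equatorial C2 oxanyl group, C4–Br and C5–Cl are vicinal, trans and diequatorial, with bromine on the face of the axial C1 oxygen and the C2 substituent. A bromonium ion bridging C4/C5 on that face reaches this array by chloride capture at quaternary C5; anti addition of BrCl to the alkene does not.
Stereochemistry: oxane C2 and ring C2 from L-tartrate Sharpless epoxidation of the E alkene plus SN2 inversion; oxane C5 from the chair bromoetherification; C1 from Ipc-controlled methallylboration (Felkin-matched); C4 and C5 from epoxidation anti to the axial silyloxy group, two anti openings and a thermal 1,2-halogen interchange.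

Key step: step 10

Remark: in the thermal interchange of step 10 the diequatorial isomer with chlorine on the quaternary carbon is assumed to be the more stable partner; all ring intermediates keep the target numbering even where systematic numbering would differ.

Step 1
Reactants: 1 geraniol [(2E)-3,7-dimethylocta-2,6-dien-1-ol]
Product: 2 (2S,3S)-2,3-epoxygeraniol {[(2S,3S)-3-methyl-3-(4-methylpent-3-en-1-yl)oxiran-2-yl]methanol}
Conditions: Ti(OiPr)4 (5 mol%), L-(+)-diethyl tartrate (6 mol%), t-BuOOH (2 equiv), 4 Å molecular sieves, CH2Cl2, −20 °C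
Reagents that add atoms: tert-butyl hydroperoxide, CC(C)(C)OO
Why: Sharpless asymmetric epoxidation of the allylic alcohol, in which the L-(+)-tartrate titanium catalyst delivers oxygen to the face of the 2,3-alkene that gives the (2S,3S) epoxide, while the 6,7-alkene has no directing hydroxyl and stays untouched.

Step 2
Reactants: 2 (2S,3S)-2,3-epoxygeraniol; 3 allylmagnesium bromide
Product: 4 (2R,3S)-3,7-dimethyl-2-(prop-2-en-1-yl)oct-6-ene-1,3-diol
Conditions: 3 (3 equiv), CuBr·SMe2 (10 mol%), THF–Et2O, −40 → −20 °C; aq NH4Cl
Reagents that add atoms: none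
Why: Copper-catalysed Grignard opening of a 2,3-epoxy alcohol, in which the fully substituted C3 is closed to attack so the allyl group enters at C2 in the SN2 sense with inversion (C2 becomes R, C3 keeps its configuration), and the low temperature holds back Payne migration of the magnesium alkoxide.

Step 3
Reactants: 4 (2R,3S)-3,7-dimethyl-2-(prop-2-en-1-yl)oct-6-ene-1,3-diol
Product: 5 (2R)-2-[(2S,5R)-5-bromo-2,6,6-trimethyloxan-2-yl]pent-4-en-1-ol
Conditions: 2,4,4,6-tetrabromocyclohexa-2,5-dienone (1.1 equiv), MeNO2, 0 °C → rt, dark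
Reagents that add atoms: 2,4,4,6-tetrabromocyclohexa-2,5-dienone, O=C1C(Br)=CC(Br)(Br)C=C1Br
Why: Bromonium-induced 6-endo (Markovnikov) cycloetherification of the tertiary alcohol onto the trisubstituted alkene, which is far more nucleophilic than the allyl alkene; a chair-like transition state with bromine and the branched C2 substituent equatorial (C2 methyl axial) should set oxane C5 as R, and the C5 epimer and the 5-exo tetrahydrofuran isomer are removed by chromatography.

Step 4
Reactants: 5 (2R)-2-[(2S,5R)-5-bromo-2,6,6-trimethyloxan-2-yl]pent-4-en-1-ol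
Product: 6 (2S)-2-[(2S,5R)-5-bromo-2,6,6-trimethyloxan-2-yl]pent-4-enal
Conditions: Dess–Martin periodinane (1.3 equiv), pyridine, CH2Cl2, 0 °C → rt; used without chromatography
Reagents that add atoms: none
Why: Dess–Martin oxidation of a primary alcohol under buffered, non-basic conditions, so that the α stereocentre is not enolised and the β ring oxygen is not eliminated before the aldehyde is taken on.

Step 5
Reactants: 6 (2S)-2-[(2S,5R)-5-bromo-2,6,6-trimethyloxan-2-yl]pent-4-enal; 7 2-methylallylmagnesium chloride
Product: 9 (4S,5R)-5-[(2S,5R)-5-bromo-2,6,6-trimethyloxan-2-yl]-2-methylocta-1,7-dien-4-ol, via diisopinocampheylborinate ester 8 (not isolated)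
Conditions: (−)-Ipc2BOMe [antipode from (+)-α-pinene, 1.5 equiv], 7 (1.4 equiv), Et2O, −78 °C → rt; then 6, −78 °C; then 3 M NaOH, 30% H2O2, 0 °C → rt
Reagents that add atoms: none
Why: Brown asymmetric methallylboration through a closed chair (Zimmerman–Traxler) transition state, in which the reagent made in the flask from 7 and (−)-Ipc2BOMe adds to the Si face of the aldehyde, which is also the Felkin–Anh face of this α-branched aldehyde (matched case), so the carbinol carbon should be set as S.

Step 6
Reactants: 9 (4S,5R)-5-[(2S,5R)-5-bromo-2,6,6-trimethyloxan-2-yl]-2-methylocta-1,7-dien-4-ol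
Product: 10 (1S,2R)-2-[(2S,5R)-5-bromo-2,6,6-trimethyloxan-2-yl]-5-methylcyclohex-4-en-1-ol
Conditions: second-generation Grubbs catalyst (H2IMes)(PCy3)Cl2Ru=CHPh (3 mol%), CH2Cl2 (5 mM), 40 °C
Reagents that add atoms: none
Why: Ring-closing olefin metathesis between the monosubstituted and the 1,1-disubstituted alkene closes the six-membered ring as a trisubstituted cyclohexene with loss of ethene, and the ruthenium carbene tolerates the free alcohol, the ether and the secondary bromide.

Step 7
Reactants: 10 (1S,2R)-2-[(2S,5R)-5-bromo-2,6,6-trimethyloxan-2-yl]-5-methylcyclohex-4-en-1-ol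
Product: 11 tert-butyl({(1S,2R)-2-[(2S,5R)-5-bromo-2,6,6-trimethyloxan-2-yl]-5-methylcyclohex-4-en-1-yl}oxy)dimethylsilane
Conditions: TBSOTf (1.5 equiv), 2,6-lutidine (3 equiv), CH2Cl2, −78 → 0 °C
Reagents that add atoms: tert-butyldimethylsilyl trifluoromethanesulfonate, CC(C)(C)[Si](C)(C)OS(=O)(=O)C(F)(F)F
Why: Silylation of a hindered secondary alcohol with a silyl triflate and a non-nucleophilic base, which removes hydroxyl-directed delivery in the epoxidation, leaves a bulky non-participating axial group at C1 and masks this alcohol while the second hydroxyl is activated in step 10.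

Step 8
Reactants: 11 tert-butyl({(1S,2R)-2-[(2S,5R)-5-bromo-2,6,6-trimethyloxan-2-yl]-5-methylcyclohex-4-en-1-yl}oxy)dimethylsilane
Product: 12 tert-butyl({(1S,2R,4R,5S)-2-[(2S,5R)-5-bromo-2,6,6-trimethyloxan-2-yl]-4,5-epoxy-5-methylcyclohexyl}oxy)dimethylsilane
Conditions: m-CPBA (1.2 equiv), CH2Cl2, 0 °C
Reagents that add atoms: 3-chloroperoxybenzoic acid, OOC(=O)c1cccc(Cl)c1
Why: Prilezhaev epoxidation of the trisubstituted alkene, in which the axial C1 silyloxy group (the oxanyl group being equatorial) is 1,3-related to C5 and shields its face, so the peracid should attack from the other side and place the epoxide oxygen trans to the C1 and C2 substituents.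

Step 9
Reactants: 12 tert-butyl({(1S,2R,4R,5S)-2-[(2S,5R)-5-bromo-2,6,6-trimethyloxan-2-yl]-4,5-epoxy-5-methylcyclohexyl}oxy)dimethylsilane
Product: 13 (1S,2R,4R,5R)-5-bromo-2-[(2S,5R)-5-bromo-2,6,6-trimethyloxan-2-yl]-1-[(tert-butyldimethylsilyl)oxy]-5-methylcyclohexan-4-ol (target numbering)
Conditions: MgBr2·OEt2 (2 equiv), Et2O–toluene, −20 → 0 °C; aq NH4Cl
Reagents that add atoms: magnesium bromide diethyl etherate, [Mg+2].[Br-].[Br-].CCOCC
Why: Lewis-acid-assisted halide opening of a cyclohexene oxide under the Fürst–Plattner rule, where anti attack of bromide at tertiary C5 is both the trans-diaxial and the Markovnikov mode and should give axial C5–Br on the face of the C1 and C2 substituents with axial C4–OH on the opposite face.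

Step 10
Reactants: 13 (1S,2R,4R,5R)-5-bromo-2-[(2S,5R)-5-bromo-2,6,6-trimethyloxan-2-yl]-1-[(tert-butyldimethylsilyl)oxy]-5-methylcyclohexan-4-ol
Product: 17 tert-butyl({(1S,2R,4S,5S)-4-bromo-2-[(2S,5R)-5-bromo-2,6,6-trimethyloxan-2-yl]-5-chloro-5-methylcyclohexyl}oxy)dimethylsilane, via alkoxyphosphonium chloride 14 (not isolated), via bromonium chloride 15 (not isolated), via diaxial 5-bromo-4-chloro isomer 16 (not isolated)
Conditions: Ph3P/N-chlorosuccinimide (1.3 equiv each, premixed), CH2Cl2, 0 °C → rt; then MeCN, 60 °C until the diaxial isomer is consumed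
Reagents that add atoms: N-chlorosuccinimide, O=C1CCC(=O)N1Cl
Why: The premixed phosphine/N-chlorosuccinimide reagent turns the axial C4 hydroxyl of 13 into alkoxyphosphonium salt 14, which the antiperiplanar axial C5 bromine displaces from the rear to give bromonium ion 15 bridging C4/C5 on the face of the C1 and C2 substituents. Chloride opens 15 anti to bromine either at tertiary C5, which gives 17 directly, or at C4, which gives the diaxial 5-bromo-4-chloro isomer 16; on warming in a polar solvent 16 should re-ionise through the same bridged ion pair and the two halogens change places suprafacially until the diequatorial tertiary chloride/secondary bromide 17 remains. The closest known reaction types are the neighbouring-bromine-assisted substitution of trans-diaxial β-bromo alcohols with retention and the thermal diaxial-to-diequatorial rearrangement of vicinal dihalides, bromochlorides included, on cyclohexane and steroid frameworks. No ring is closed apart from the transient three-membered bromonium ring. The new C5 centre (Cl) is set by anti opening of the bromonium ion, and the new C4 centre (Br) by the face of that ion, which the configuration of the C5 bromine of 13 fixes. The selectivity needed is the site of chloride capture, and two things secure it: the cationic character of tertiary C5 favours direct capture there, and the anchoring equatorial oxanyl group makes 16, with its syn-diaxial C5–Br/C1–O contact and bromine on the quaternary carbon, the less stable partner of the interchange.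

Step 11
Reactants: 17 tert-butyl({(1S,2R,4S,5S)-4-bromo-2-[(2S,5R)-5-bromo-2,6,6-trimethyloxan-2-yl]-5-chloro-5-methylcyclohexyl}oxy)dimethylsilane
Product: 18 (1S,2R,4S,5S)-4-bromo-2-[(2S,5R)-5-bromo-2,6,6-trimethyloxan-2-yl]-5-chloro-5-methylcyclohexan-1-ol (CNP0323120.1)
Conditions: HF·pyridine, THF–pyridine, 0 °C → rt
Reagents that add atoms: none
Why: Fluoride-mediated cleavage of the silyl ether under acidic, non-basic conditions, which should leave the tertiary chloride and both secondary bromides untouched and affects no stereocentre.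

Compound list
1 | geraniol, (2E)-3,7-dimethylocta-2,6-dien-1-ol | CC(C)=CCC/C(C)=C/CO | starting material
2 | (2S,3S)-2,3-epoxygeraniol, [(2S,3S)-3-methyl-3-(4-methylpent-3-en-1-yl)oxiran-2-yl]methanol | OC[C@@H]1O[C@@]1(C)CCC=C(C)C | intermediate
3 | allylmagnesium bromide | C=CC[Mg]Br | starting material
4 | (2R,3S)-3,7-dimethyl-2-(prop-2-en-1-yl)oct-6-ene-1,3-diol | OC[C@@H](CC=C)[C@@](C)(O)CCC=C(C)C | intermediate
5 | (2R)-2-[(2S,5R)-5-bromo-2,6,6-trimethyloxan-2-yl]pent-4-en-1-ol | CC1(C)O[C@](C)([C@@H](CO)CC=C)CC[C@H]1Br | intermediate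
6 | (2S)-2-[(2S,5R)-5-bromo-2,6,6-trimethyloxan-2-yl]pent-4-enal | CC1(C)O[C@](C)([C@@H](C=O)CC=C)CC[C@H]1Br | intermediate
7 | 2-methylallylmagnesium chloride | CC(=C)C[Mg]Cl | starting material
8 | O-diisopinocampheylboryl derivative of 9 (borinate ester, isopinocampheyl groups as in (−)-Ipc2BOMe) | CC1(C)O[C@](C)([C@H](CC=C)[C@@H](OB([C@@H]2C[C@@H]3C[C@H]([C@H]2C)C3(C)C)[C@@H]2C[C@@H]3C[C@H]([C@H]2C)C3(C)C)CC(C)=C)CC[C@H]1Br | intermediate
9 | (4S,5R)-5-[(2S,5R)-5-bromo-2,6,6-trimethyloxan-2-yl]-2-methylocta-1,7-dien-4-ol | CC1(C)O[C@](C)([C@H](CC=C)[C@@H](O)CC(C)=C)CC[C@H]1Br | intermediate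
10 | (1S,2R)-2-[(2S,5R)-5-bromo-2,6,6-trimethyloxan-2-yl]-5-methylcyclohex-4-en-1-ol | CC1(C)O[C@](C)([C@@H]2CC=C(C)C[C@@H]2O)CC[C@H]1Br | intermediate
11 | tert-butyldimethylsilyl ether of 10 | CC1(C)O[C@](C)([C@@H]2CC=C(C)C[C@@H]2O[Si](C)(C)C(C)(C)C)CC[C@H]1Br | intermediate
12 | (1S,2R,4R,5S)-4,5-epoxide of 11, epoxide oxygen trans to the C1 silyloxy and C2 oxanyl groups | CC1(C)O[C@](C)([C@@H]2C[C@H]3O[C@@]3(C)C[C@@H]2O[Si](C)(C)C(C)(C)C)CC[C@H]1Br | intermediate
13 | (1S,2R,4R,5R)-5-bromo-4-hydroxy silyl ether, trans-diaxial bromohydrin (axial C5–Br cis to the C1/C2 groups, axial C4–OH) | CC1(C)O[C@](C)([C@@H]2C[C@@H](O)[C@](C)(Br)C[C@@H]2O[Si](C)(C)C(C)(C)C)CC[C@H]1Br | intermediate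
14 | triphenylphosphonium ether of 13 at the C4 oxygen, chloride salt | CC1(C)O[C@](C)([C@@H]2C[C@@H](O[P+](c3ccccc3)(c3ccccc3)c3ccccc3)[C@](C)(Br)C[C@@H]2O[Si](C)(C)C(C)(C)C)CC[C@H]1Br.[Cl-] | intermediate
15 | bromonium ion bridging C4 and C5 on the face of the C1 and C2 substituents, chloride counter-ion | CC1(C)O[C@](C)([C@@H]2C[C@@H]3[Br+][C@]3(C)C[C@@H]2O[Si](C)(C)C(C)(C)C)CC[C@H]1Br.[Cl-] | intermediate
16 | (1S,2R,4R,5R)-5-bromo-4-chloro silyl ether, diaxial regioisomer of 17 | CC1(C)O[C@](C)([C@@H]2C[C@@H](Cl)[C@](C)(Br)C[C@@H]2O[Si](C)(C)C(C)(C)C)CC[C@H]1Br | intermediate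
17 | tert-butyl({(1S,2R,4S,5S)-4-bromo-2-[(2S,5R)-5-bromo-2,6,6-trimethyloxan-2-yl]-5-chloro-5-methylcyclohexyl}oxy)dimethylsilane | CC1(C)O[C@](C)([C@@H]2C[C@H](Br)[C@@](C)(Cl)C[C@@H]2O[Si](C)(C)C(C)(C)C)CC[C@H]1Br | intermediate
18 | (1S,2R,4S,5S)-4-bromo-2-[(2S,5R)-5-bromo-2,6,6-trimethyloxan-2-yl]-5-chloro-5-methylcyclohexan-1-ol | CC1(C)O[C@](C)([C@@H]2C[C@H](Br)[C@@](C)(Cl)C[C@@H]2O)CC[C@H]1Br | target

Total steps: 11. Longest linear sequence: 11 steps, from geraniol 1 to 18.

Steps most likely to fail

Step 10. Chloride capture of the bromonium ion may run mainly at the secondary carbon, and the thermal interchange may stall before the diaxial isomer is used up. Loss of HBr from the tertiary bromide, or transfer of positive bromine to phosphorus, would cost further material. The fallback sets out from 11 and returns at 17, and it places the two halogens by substitution instead of by the relay.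
- Dihydroxylation of 11 (OsO4 cat., N-methylmorpholine N-oxide, acetone–water) on the face away from the axial silyloxy group should give the (1S,2R,4R,5S)-cis-4,5-diol F1, both hydroxyls trans to the C1 and C2 substituents.
- SOCl2/Et3N and then RuCl3 (cat.)/NaIO4 should convert it into the cyclic sulfate F2.
- LiBr in THF should open F2 at secondary C4, whose C–O bond is axial, with inversion. Hydrolysis of the sulfate monoester (cat. H2SO4, moist THF) then frees the (1S,2R,4S,5S)-4-bromo tertiary alcohol F3, with equatorial C4–Br cis to the C1/C2 groups and C5–OH on the other face.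
- SOCl2 in ether without base should replace the tertiary hydroxyl by chloride with retention, by internal return from the chlorosulfite ion pair; a bromine-bridged cation would open to the same isomer. This gives 17.

Step 3. Closure may run in the 5-exo sense to the tetrahydrofuran, and the face selectivity of bromonium formation may be poor. The fallback sets out from 4 and returns at 5.
- Shi epoxidation of the trisubstituted alkene of 4 should give the (6R)-epoxy diol F4 under reagent control. It uses the fructose-derived ketone antipode that gives the (6R)-epoxide, with Oxone (2KHSO5·KHSO4·K2SO4), K2CO3 buffer, MeCN–dimethoxymethane–water, 0 °C.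
- Camphorsulfonic acid in CH2Cl2 should close F4 in the 5-exo mode with inversion to the tetrahydrofuran carbinol F5.
- Bromotrimethylsilane with catalytic ZnBr2 should then ionise the tertiary carbinol. The ring oxygen bridges to a bicyclic epoxonium ion, and bromide opens it at the secondary carbon with inversion. This ring expansion, the course known for tetrahydrofuranyl carbinol derivatives, should give oxane 5 after methanolic work-up, with the C–Br configuration fixed by the epoxide.

Step 4. The aldehyde 6 may epimerise at its α-carbon, or lose the ring ether oxygen by β-elimination, while it is formed and handled. The fallback sets out from 5 and returns at 9 in one operation. It is an iridium-catalysed transfer-hydrogenative methallylation from the alcohol oxidation level (methallyl chloride, [Ir(cod)Cl]2, a chiral bisphosphine of the SEGPHOS type chosen for the (S)-carbinol, 4-cyano-3-nitrobenzoic acid, Cs2CO3, THF, 60 °C). The aldehyde forms only transiently and is coupled under catalyst control, so no new compound is isolated on the way.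

Further compounds
F1 | step 10 | (1S,2R,4R,5S)-2-[(2S,5R)-5-bromo-2,6,6-trimethyloxan-2-yl]-1-[(tert-butyldimethylsilyl)oxy]-5-methylcyclohexane-4,5-diol (target numbering) | CC1(C)O[C@](C)([C@@H]2C[C@@H](O)[C@@](C)(O)C[C@@H]2O[Si](C)(C)C(C)(C)C)CC[C@H]1Br
F2 | step 10 | 4,5-cyclic sulfate of F1 | CC1(C)O[C@](C)([C@@H]2C[C@H]3OS(=O)(=O)O[C@@]3(C)C[C@@H]2O[Si](C)(C)C(C)(C)C)CC[C@H]1Br
F3 | step 10 | (1S,2R,4S,5S)-4-bromo-2-[(2S,5R)-5-bromo-2,6,6-trimethyloxan-2-yl]-1-[(tert-butyldimethylsilyl)oxy]-5-methylcyclohexan-5-ol (target numbering) | CC1(C)O[C@](C)([C@@H]2C[C@H](Br)[C@@](C)(O)C[C@@H]2O[Si](C)(C)C(C)(C)C)CC[C@H]1Br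
F4 | step 3 | (2R,3S)-5-[(2R)-3,3-dimethyloxiran-2-yl]-3-methyl-2-(prop-2-en-1-yl)pentane-1,3-diol | OC[C@@H](CC=C)[C@@](C)(O)CC[C@H]1OC1(C)C
F5 | step 3 | (2R)-2-[(2S,5S)-5-(2-hydroxypropan-2-yl)-2-methyloxolan-2-yl]pent-4-en-1-ol | OC[C@@H](CC=C)[C@]1(C)CC[C@H](O1)C(C)(C)O
F0 | step 4 | none | none
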